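The earlier runs and the new flask are simulated for substances that don't exist, and the scatter is random.

**Earlier runs.** Maple and elm are your two earlier flasks, and you judge spring and dawn by them.

| setting | maple | elm | spring | dawn |
|---|---|---|---|---|
| starting material | 20 mM | 20 mM | 20 mM | 20 mM |
| precatalyst | 0.45 mol% | 0.78 mol% | 0.6 mol% | 0.38 mol% |
| remark | run made earlier | run made earlier |  |  |
| time |  |  | 120 h | 40 h |

- maple (time / h: target / %): 5.00: 16.9; 15.0: 42.1; 25.0: 48.7; 40.0: 50.5
- elm (time / h: target / %): 3.00: 13.7; 8.00: 38.4; 15.0: 48.8; 40.0: 50.3

(each reading ± 0.3 percentage points)

- the earlier runs were read with a standard deviation of 0.3 percentage points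
- steps thought possible: starting material + catalyst <-> target + catalyst; target <-> isomer of the product; isomer of the product + catalyst <-> starting material + catalyst; precatalyst -> catalyst

- the flask that ends with the higher amount of target, in percent of the starting material charged, or "neither" when 2 percentage points or less lies between them (spring / dawn / neither)
- final target, as a percentage of the starting material charged, in spring
- final target, as a percentage of the starting material charged, in dawn

**Upper bound.** The last readings of maple and elm average 50.4%. I take that plateau as the ceiling for spring and dawn.

**Lower bound.** Use a catalyst clock: hours after a lag of 3.00 h, scaled by loading over maple's loading. This replaces the rising catalyst curve by its mean. Maple at 25.0 h has 22.0 h on this clock and reads 48.7%. Dawn at 40 h has 31.2 h, which is more than maple, so I put dawn above that reading.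

**Tightening.** Maple's gap to the plateau shrinks from 8.3 percentage points at 15.0 h to 1.7 points at 25.0 h. That gives the closing rate, the pseudo-first-order rate of the gap per clock hour, read with the scatter of those readings: 0.159 h⁻¹. Dawn's gap is then 0.39 points, which puts dawn at 50.0%. With no lag, dawn's gap is 0.42 points, so the lag moves that gap by less than the scatter. Spring has 156 h on the clock, so its gap is less than the scatter. Dawn's gap is less than the margin, so I say neither.

**The forecast.** The forecast gives 50.2% for spring, 50% for dawn, and neither. Its dawn lies inside my bracket. Its spring stands below my ceiling, and of a possible loss it says “any loss should be small, though it could lower spring slightly”.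

**The result.** Spring gives 50.2% and dawn 49.9%, so the answer is neither.

    starting material + catalyst ⇌ target + catalyst, rate k1*[starting material]*[catalyst] forward; the back reaction follows from the equilibrium constant (K = 1.20, k = 14.0 L mol⁻¹ min⁻¹)
    target ⇌ isomer of the product (K = 0.160, k = 8.40 × 10⁻⁵ min⁻¹)
    isomer of the product + catalyst ⇌ starting material + catalyst, rate k3*[catalyst]*[isomer of the product] forward; the back reaction follows from the equilibrium constant (k = 7.60 L mol⁻¹ min⁻¹)
    precatalyst → catalyst (k = 0.00620 min⁻¹)

Spring holds 8.03% of isomer of the product at the end, and ten times the time makes no difference to its target. Now use the closing rate on dawn at 20.0 h. The clock shows 14.4 h, the gap is 5.7 points, and the target comes to 44.7%. Dawn held 44.9% of target then.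

**Second flask.** Take dawn with 0.095 mol% of precatalyst, read at 40.0 h. Its clock shows 7.81 h, so the gap is 16 points and the target 34.4%. The computed flask gives 34.6% of target.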